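**Remark on the chemistry.** Ring A is numbered C1 (carboxyl-bearing carbon) to C6 (carbon bearing the ether oxygen), ring B C1' (ether oxygen) to C6' (formyl-bearing carbon). The enamine double bond of 18 is drawn E and the enol geometry of 19 is left open; both are mobile push–pull alkenes and their geometry has no consequence.

## Analysis of the target

Tenellic acid B is a diaryl ether of two tetrasubstituted benzene rings. Ring A carries a carboxyl group at C1, a methoxy group at C2, the (S)-1-hydroxy-3-methylbutyl chain at C3, hydrogen at C4 and C5, and the ether oxygen at C6. Ring B carries the ether oxygen at C1', a free hydroxyl at C2', a methyl group at C4' and a formyl group at C6'. The only stereocentre is the benzylic carbinol carbon on C3, so the problem is one of absolute configuration alone. That carbinol sits ortho to the methoxy group and para to the aryloxy group, so it should ionise easily in acid, with racemisation or elimination to a styrene. The aldehyde, the free acid and the catechol-type phenol add further constraints on the endgame. The central difficulty is the ether: its oxygen is flanked by the carboxyl on ring A and by both a hydroxyl and a formyl group on ring B, so a coupling of a 2,6-disubstituted phenol with an ortho-substituted arene would be badly hindered. The strategy rests on one feature: the contiguous array C1 (carboxyl), C2 (methoxy), C3 (alkyl), C4 (H) of ring A is the array C3 to C6 of a 3-carboalkoxy-4-methoxy-2-pyrone, and the two remaining atoms, C5 (H) and C6 (O-aryl), are an alkyne whose oxygen already carries ring B.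

## Retrosynthetic reasoning

**Endgame.** Tenellic acid B 25 is traced back to the silyl ether 24, then to the bis-allyl aldehyde 23 and the acetal 22. The order is dictated by the acid-labile benzylic carbinol: the one acidic operation (opening of the acetal) is placed while the carbinol is still silylated, the acid and the ring B phenol are then freed together under neutral conditions, and the silyl group leaves last with a fluoride source. No C–C or C–O bond of the skeleton is touched after 22.

**Ring A (key disconnection).** In 22 the bonds C4–C5 and C1–C6 of ring A are cut. This is the only place where a two-bond cut leaves a diene with the ester, methoxy and side chain already in sequence, namely pyrone 20, and a two-carbon partner that brings the ether oxygen, namely ethynyl ether 9. The gain is twofold: all four substituents of ring A are fixed by the ring synthesis, and the hindered C6–O bond is never made on an arene. The forward reaction has to be regioselective (oxygen-bearing alkyne carbon onto the ester-bearing pyrone carbon) and has to aromatise without an oxidant, which the expulsion of the lactone bridge provides.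

**Ynol ether 9.** The O–C(sp) bond is cut back to the dichlorovinyl ether 7 and, through aldehyde 6, to phenol 4 and trichloroethylene 5. The hindered, hydrogen-bonded phenol oxygen is thus bonded to a small linear two-carbon electrophile, where steric demand is minimal. The aldehyde must be masked as the dioxolane before the organolithium step that unveils the alkyne.

**Ring B oxygenation.** Phenol 4 goes back to catechol 3, to aldehyde 2 and to creosol 1. Creosol already has the methyl group para to the hydroxyl and only one free ortho position, so formylation can only give the required pattern. The methyl ether is exchanged for an allyl ether because ring A must keep its own methyl ether to the end.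

**Pyrone ring, O1–C2 and C5–C6.** Pyrone 20 is opened at the lactone C–O bond to the formyl enol 19 and its enamine precursor 18, and the one-carbon unit C6 is then removed to give the methoxyalkylidene malonate 17. Cutting here uses the vinylogous acidity of the methylene group of 17 to introduce C6 at the aldehyde oxidation level with an amide acetal, and one of the two equivalent esters of the malonate is always placed correctly for lactonisation.

**C3–C4 bond and the methyl ether.** Enol ether 17 comes from acylmalonate 16 by O-methylation, and 16 from acid 13 and diallyl malonate 14 by C-acylation. The malonate supplies pyrone C2, C3 and the ester that activates the diene; the acid carbon becomes C4, so its oxygen becomes the C2 methoxy oxygen of ring A.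

**Stereocentre.** Acid 13 is traced through ester 12 and hydroxy ester 11 to keto ester 10. The carbinol configuration is set at the very start by catalyst-controlled hydrogenation of a β-keto ester with a chiral diphosphine–ruthenium catalyst, the most dependable way to a single enantiomer of this unit, and is then only carried.

## Alternatives that were turned down

**Alternative 1:** Danheiser benzannulation of ring A. The disconnection cuts C1–C2, C2–C3 and C5–C6 (C4–C5 arises in the Wolff shift). In the forward step, irradiation of the diazo enone (S,E)-5-(tert-butyldimethylsilyloxy)-1-diazo-7-methyloct-3-en-2-one A2 would give a vinylketene, which adds the internal ynol ether 2-{3-(methoxymethoxy)-2-[3-(4-methoxybenzyloxy)prop-1-ynyloxy]-5-methylphenyl}-1,3-dioxolane A3. Cyclobutenone opening and 6π closure would give the phenol 3-[2-(1,3-dioxolan-2-yl)-6-(methoxymethoxy)-4-methylphenoxy]-6-[(S)-1-(tert-butyldimethylsilyloxy)-3-methylbutyl]-2-[(4-methoxybenzyloxy)methyl]phenol A1.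
- In its favour: the ketene [2+2] with an ynol ether is intrinsically fast and regioselective near room temperature, and the internal ynol ether A3 is sturdier than a terminal one. On reactivity and thermal demand of the bond-forming event this alternative is stronger than the chosen one.
- Against it: A1 has ring A at the wrong functional level. C2 is a free phenol and C1 a protected hydroxymethyl group, so O-methylation, debenzylation and two oxidations must follow before the same deprotections begin. The methoxymethyl group on ring B needs acid stronger than the benzylic carbinol tolerates, and A2 needs its own multi-step preparation with a photochemical step.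
- Comparison: the chosen route delivers ester and methyl ether directly from the ring synthesis and needs three steps after the key step instead of seven or more, with no redox adjustment.

**Alternative 2:** Robinson annulation that builds ring B on the ether oxygen. The disconnection cuts C3'–C4' and C1'=C6' of ring B. In the forward step the β-keto ester tert-butyl 6-[4-(allyloxy)-2,4-dioxobutoxy]-3-[(S)-1-(tert-butyldimethylsilyloxy)-3-methylbutyl]-2-methoxybenzoate A5 would add to methyl (E)-2-oxopent-3-enoate A6 under mild base and then condense through its aryloxy-bearing carbon. The product would be the cyclohexenone allyl 3-{2-(tert-butoxycarbonyl)-4-[(S)-1-(tert-butyldimethylsilyloxy)-3-methylbutyl]-3-methoxyphenoxy}-4-(methoxycarbonyl)-6-methyl-2-oxocyclohex-3-ene-1-carboxylate A4.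
- In its favour: every step is ionic and near room temperature, no fragile alkyne is involved, and the ether oxygen is attached by simple O-alkylation of a ring A phenol. On mildness it is stronger than the chosen route.
- Against it: the hard ring, ring A with its four contiguous substituents and the stereocentre, must be made beforehand by other means, so the key step does not address the main problem. A4 is still two oxidation-state adjustments and one decarboxylation away from ring B (deallylation–decarboxylation, dehydrogenation to the phenol beside a benzylic silyl ether, selective reduction of one ester to the aldehyde beside the tert-butyl ester). The ring closure must go through the less acidic of two enolisable positions, and the tert-butyl ester leaves only in strong acid.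
- Comparison: the chosen route constructs the harder ring and takes ring B from a commercial phenol at the correct oxidation level.

**Alternative 3:** Aryne three-component coupling. The disconnection cuts the C6–O and C1–carboxyl bonds without closing a ring. In the forward step, fluoride-induced elimination from 4-[(S)-1-(tert-butyldimethylsilyloxy)-3-methylbutyl]-3-methoxy-2-(trimethylsilyl)phenyl trifluoromethanesulfonate A8 would give the C1–C6 aryne. The caesium salt of 2-(allyloxy)-6-(1,3-dioxolan-2-yl)-4-methylphenol A9 would add at C6 and the C1 aryl anion would be carboxylated, giving 6-[2-(allyloxy)-6-(1,3-dioxolan-2-yl)-4-methylphenoxy]-3-[(S)-1-(tert-butyldimethylsilyloxy)-3-methylbutyl]-2-methoxybenzoic acid A7.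
- In its favour: it is the most convergent plan, runs at low temperature, has its regiochemistry directed by the methoxy group, and A7 needs the same three deprotections as the chosen intermediate. Its endgame is as short, and its key step milder.
- Against it: A8 is itself a fully substituted benzene with the stereocentre, and would need a long sequence of directed metalations, which is exactly the contiguous-substitution problem that a ring synthesis avoids. The nucleophile is a 2,6-disubstituted phenoxide that must outcompete fluoride, and it is reversibly masked by the carboxylating gas. The flanked aryl anion must also be carboxylated faster than it is protonated.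
- Comparison: the chosen route uses a two-component reaction whose regiochemistry follows from polarity, and its diene is built from acyclic materials in seven steps.

Key step: step 14

## Route

Step 1
Reactants: 1 2-methoxy-4-methylphenol (creosol)
Product: 2 2-hydroxy-3-methoxy-5-methylbenzaldehyde
Conditions: MgCl2, Et3N, (CH2O)n, MeCN, reflux; then aq. HCl
Reagents that add atoms: paraformaldehyde (as formaldehyde), C=O
Why: Magnesium-mediated ortho-formylation of a phenol; the magnesium phenoxide delivers formaldehyde to the only free ortho position (the other is methoxylated, the para position methylated) and a second equivalent of formaldehyde oxidises the benzylic alkoxide to the aldehyde by hydride transfer.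

Step 2
Reactants: 2 2-hydroxy-3-methoxy-5-methylbenzaldehyde
Product: 3 2,3-dihydroxy-5-methylbenzaldehyde
Conditions: BBr3, CH2Cl2, −78 → 0 °C; then H2O
Reagents that add atoms: none
Why: Lewis-acid cleavage of an aryl methyl ether (bromide attacks the methyl group of the boron-coordinated ether); the aldehyde tolerates BBr3 at low temperature, as in the conversion of related o-vanillins into catechol aldehydes.

Step 3
Reactants: 3 2,3-dihydroxy-5-methylbenzaldehyde
Product: 4 3-(allyloxy)-2-hydroxy-5-methylbenzaldehyde
Conditions: NaH (2.2 equiv), DMSO, rt; then allyl bromide (1.0 equiv), rt; aq. HCl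
Reagents that add atoms: allyl bromide, C=CCBr
Why: Williamson etherification of the dianion; the C2 oxide is conjugated with and chelated to the formyl group and is the weaker nucleophile, so one equivalent of halide should alkylate the C3 oxide selectively.

Step 4
Reactants: 4 3-(allyloxy)-2-hydroxy-5-methylbenzaldehyde; 5 trichloroethylene
Product: 6 3-(allyloxy)-2-[(E)-1,2-dichlorovinyloxy]-5-methylbenzaldehyde
Conditions: K2CO3, DMF, 70 °C
Reagents that add atoms: none
Why: Base-induced elimination of HCl from trichloroethylene gives dichloroacetylene in low concentration, to which the phenoxide adds in anti fashion (nucleophilic vinylation); the small linear electrophile is what allows the doubly flanked oxygen to react.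

Step 5
Reactants: 6 3-(allyloxy)-2-[(E)-1,2-dichlorovinyloxy]-5-methylbenzaldehyde
Product: 7 2-{3-(allyloxy)-2-[(E)-1,2-dichlorovinyloxy]-5-methylphenyl}-1,3-dioxolane
Conditions: HOCH2CH2OH, TsOH·H2O (cat.), PhH, reflux (Dean–Stark)
Reagents that add atoms: ethylene glycol, OCCO
Why: Acid-catalysed acetalisation with azeotropic removal of water; the electron-poor dichlorovinyl ether is not protonated under these conditions, and the aldehyde must be masked before the organolithium step.

Step 6
Reactants: 7 2-{3-(allyloxy)-2-[(E)-1,2-dichlorovinyloxy]-5-methylphenyl}-1,3-dioxolane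
Product: 9 2-[3-(allyloxy)-2-(ethynyloxy)-5-methylphenyl]-1,3-dioxolane, via lithium aryloxyacetylide 8 (not isolated)
Conditions: n-BuLi (2.3 equiv), THF, −78 → −40 °C; then aq. NH4Cl, −78 °C; used promptly
Reagents that add atoms: none
Why: Known conversion of 1,2-dichlorovinyl ethers into ynol ethers: vinylic deprotonation and β-elimination of LiCl give the chloroalkynyl ether, lithium–chlorine exchange with the second equivalent gives acetylide 8, and protonation releases the terminal ynol ether; at −78 °C these steps should be far faster than attack on the allyl ether or the acetal.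

Step 7
Reactants: 10 methyl 5-methyl-3-oxohexanoate
Product: 11 methyl (S)-3-hydroxy-5-methylhexanoate
Conditions: H2 (50 atm), RuCl2[(S)-BINAP] (cat.), MeOH, 50 °C
Reagents that add atoms: none
Why: Noyori asymmetric hydrogenation of a β-keto ester; the ester chelates to ruthenium and the (S)-diphosphine directs hydride to the face that gives the (S)-carbinol, the same sense as for simple 3-oxoalkanoates, since the ester-bearing branch keeps CIP priority over the isobutyl branch.

Step 8
Reactants: 11 methyl (S)-3-hydroxy-5-methylhexanoate
Product: 12 methyl (S)-3-(tert-butyldimethylsilyloxy)-5-methylhexanoate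
Conditions: TBSCl, imidazole, DMF, rt
Reagents that add atoms: tert-butyldimethylsilyl chloride, CC(C)(C)[Si](C)(C)Cl
Why: Standard silylation of a secondary alcohol through the N-silylimidazolium ion; the stereocentre is not involved.

Step 9
Reactants: 12 methyl (S)-3-(tert-butyldimethylsilyloxy)-5-methylhexanoate
Product: 13 (S)-3-(tert-butyldimethylsilyloxy)-5-methylhexanoic acid
Conditions: LiOH·H2O, THF/MeOH/H2O, rt; then dilute HCl to pH 3
Reagents that add atoms: lithium hydroxide, [Li+].[OH-]
Why: Saponification of a methyl ester; the secondary silyl ether is stable to aqueous LiOH at room temperature and the carboxylate, once formed, does not enolise, so β-elimination is not expected.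

Step 10
Reactants: 13 (S)-3-(tert-butyldimethylsilyloxy)-5-methylhexanoic acid; 14 diallyl malonate
Product: 16 diallyl 2-[(S)-3-(tert-butyldimethylsilyloxy)-5-methylhexanoyl]malonate, via acid chloride 15 (not isolated)
Conditions: 1-chloro-N,N,2-trimethylprop-1-en-1-amine, CH2Cl2, 0 °C → rt; then 14, MgCl2, Et3N, MeCN, 0 °C → rt; aq. HCl
Reagents that add atoms: none
Why: Acid chloride formation under neutral conditions (no HCl, so the silyl ether is safe) followed by C-acylation of the magnesium enolate of the malonate (soft enolisation with MgCl2/Et3N); the product is held as its magnesium chelate, which prevents O-acylation and a second acylation.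

Step 11
Reactants: 16 diallyl 2-[(S)-3-(tert-butyldimethylsilyloxy)-5-methylhexanoyl]malonate
Product: 17 diallyl 2-[(S)-3-(tert-butyldimethylsilyloxy)-1-methoxy-5-methylhexylidene]malonate
Conditions: Me3SiCHN2, PhMe/MeOH, 0 °C → rt
Reagents that add atoms: trimethylsilyldiazomethane, C[Si](C)(C)C=[N+]=[N-]
Why: O-Methylation of a strongly acidic tricarbonyl enol by a diazoalkane (proton transfer, then methylation of the enolate oxygen by the diazonium ion); the carbon is tertiary and hindered, so O-alkylation is expected, and the two identical esters leave no alkene geometry to control.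

Step 12
Reactants: 17 diallyl 2-[(S)-3-(tert-butyldimethylsilyloxy)-1-methoxy-5-methylhexylidene]malonate
Product: 18 diallyl 2-[(S,E)-3-(tert-butyldimethylsilyloxy)-2-(dimethylaminomethylidene)-1-methoxy-5-methylhexylidene]malonate
Conditions: Me2NCH(OMe)2, PhMe, 80–90 °C
Reagents that add atoms: N,N-dimethylformamide dimethyl acetal, COC(OC)N(C)C
Why: Amide-acetal condensation with a vinylogous C–H acid: methoxide released from the reagent deprotonates the γ-methylene of the alkoxyalkylidene malonate, the delocalised anion attacks the formamidinium ion and loss of methanol gives the push–pull dienamine, the established entry to 4-alkoxy-2-pyrone- and 2-pyridone-3-carboxylates.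

Step 13
Reactants: 18 diallyl 2-[(S,E)-3-(tert-butyldimethylsilyloxy)-2-(dimethylaminomethylidene)-1-methoxy-5-methylhexylidene]malonate
Product: 20 allyl 5-[(S)-1-(tert-butyldimethylsilyloxy)-3-methylbutyl]-4-methoxy-2-oxo-2H-pyran-3-carboxylate, via hydroxymethylidene diene 19 (not isolated)
Conditions: TsOH·H2O (1.1 equiv), THF/H2O, 0 °C → rt
Reagents that add atoms: water, O
Why: Acid hydrolysis of the enamine (C-protonation, addition of water, loss of dimethylamine) gives formyl enol 19, whose hydroxyl can always reach one of the two malonate esters and lactonises with loss of allyl alcohol to the 2-pyrone; the one equivalent of acid ends as the dimethylammonium salt, so the medium stays mild for the silyl ether and the 4-methoxy group.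

Step 14
Reactants: 20 allyl 5-[(S)-1-(tert-butyldimethylsilyloxy)-3-methylbutyl]-4-methoxy-2-oxo-2H-pyran-3-carboxylate; 9 2-[3-(allyloxy)-2-(ethynyloxy)-5-methylphenyl]-1,3-dioxolane
Product: 22 allyl 6-[2-(allyloxy)-6-(1,3-dioxolan-2-yl)-4-methylphenoxy]-3-[(S)-1-(tert-butyldimethylsilyloxy)-3-methylbutyl]-2-methoxybenzoate, via bridged bicyclic lactone 21 (not isolated)
Conditions: PhMe, 110–130 °C, sealed tube; 9 (2.5 equiv) added in portions; BHT (cat.)
Reagents that add atoms: none
Why: The 3-ester lowers the LUMO of pyrone 20 and the aryloxy group raises the HOMO of alkyne 9, so an inverse-electron-demand Diels–Alder reaction is expected; the closest known reaction type is the cycloaddition of 3-carboalkoxy-2-pyrones with ynol ethers and ketene acetals. Bond formation should be asynchronous: the unsubstituted, nucleophilic alkyne carbon attacks the electrophilic pyrone C6 first (C4–C5 of ring A) and the oxygen-bearing carbon then closes onto the ester-bearing pyrone C3 (C1–C6 of ring A). Ring A is therefore closed by an intermolecular [4+2] cycloaddition as the bridged lactone 21, which aromatises at once by retro-[4+2] loss of CO2, so no oxidant is needed. The only selectivity required is regiochemical, and it follows from the matched polarisation of the two partners, which places the ether ortho to the ester. The two bridgehead centres of 21 disappear on aromatisation, no stereocentre is created and the silyloxy-bearing carbon is a spectator. The 4-methoxy donor and the branched C5 substituent make 20 less electrophilic than simple 3-carboalkoxypyrones, hence the temperature and the portionwise excess of 9; the temperature stays well below that of an aryl allyl ether Claisen rearrangement.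

Step 15
Reactants: 22 allyl 6-[2-(allyloxy)-6-(1,3-dioxolan-2-yl)-4-methylphenoxy]-3-[(S)-1-(tert-butyldimethylsilyloxy)-3-methylbutyl]-2-methoxybenzoate
Product: 23 allyl 6-[2-(allyloxy)-6-formyl-4-methylphenoxy]-3-[(S)-1-(tert-butyldimethylsilyloxy)-3-methylbutyl]-2-methoxybenzoate
Conditions: PPTS, acetone/H2O, 50 °C
Reagents that add atoms: water, O
Why: Mild acid-catalysed acetal hydrolysis (transacetalisation to acetone); it is run while the benzylic oxygen is still silylated, and PPTS is too weak an acid to ionise that position or to cleave a secondary silyl ether.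

Step 16
Reactants: 23 allyl 6-[2-(allyloxy)-6-formyl-4-methylphenoxy]-3-[(S)-1-(tert-butyldimethylsilyloxy)-3-methylbutyl]-2-methoxybenzoate
Product: 24 3-[(S)-1-(tert-butyldimethylsilyloxy)-3-methylbutyl]-6-(2-formyl-6-hydroxy-4-methylphenoxy)-2-methoxybenzoic acid
Conditions: Pd(PPh3)4 (cat.), TolSO2Na (2.5 equiv), THF/MeOH, rt; then dilute HCl to pH 3
Reagents that add atoms: none
Why: Tsuji–Trost deallylation: zerovalent palladium ionises both the allyl ester and the aryl allyl ether (carboxylate and phenoxide are good leaving groups) to π-allyl complexes that the sulfinate captures; this scavenger is neither basic nor able to condense with the aldehyde.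

Step 17
Reactants: 24 3-[(S)-1-(tert-butyldimethylsilyloxy)-3-methylbutyl]-6-(2-formyl-6-hydroxy-4-methylphenoxy)-2-methoxybenzoic acid
Product: 25 tenellic acid B, 6-(2-formyl-6-hydroxy-4-methylphenoxy)-3-[(S)-1-hydroxy-3-methylbutyl]-2-methoxybenzoic acid
Conditions: Bu4NF (excess), THF, 0 °C → rt; then aq. NH4Cl
Reagents that add atoms: none
Why: Fluoride-induced desilylation driven by the Si–F bond; the medium is buffered by the carboxylate and phenoxide, no acid touches the benzylic carbinol, and the C–O bond of the stereocentre is not broken, so the (S) configuration is retained.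

## Compound list

1 | 2-methoxy-4-methylphenol (creosol) | COc1cc(C)ccc1O | starting material
2 | 2-hydroxy-3-methoxy-5-methylbenzaldehyde | COc1cc(C)cc(C=O)c1O | intermediate
3 | 2,3-dihydroxy-5-methylbenzaldehyde | Cc1cc(O)c(O)c(C=O)c1 | intermediate
4 | 3-(allyloxy)-2-hydroxy-5-methylbenzaldehyde | C=CCOc1cc(C)cc(C=O)c1O | intermediate
5 | trichloroethylene | ClC=C(Cl)Cl | starting material
6 | 3-(allyloxy)-2-[(E)-1,2-dichlorovinyloxy]-5-methylbenzaldehyde | C=CCOc1cc(C)cc(C=O)c1O/C(Cl)=C\Cl | intermediate
7 | 2-{3-(allyloxy)-2-[(E)-1,2-dichlorovinyloxy]-5-methylphenyl}-1,3-dioxolane | C=CCOc1cc(C)cc(C2OCCO2)c1O/C(Cl)=C\Cl | intermediate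
8 | lithium [2-(allyloxy)-6-(1,3-dioxolan-2-yl)-4-methylphenoxy]acetylide | [Li]C#COc1c(OCC=C)cc(C)cc1C1OCCO1 | intermediate (not isolated)
9 | 2-[3-(allyloxy)-2-(ethynyloxy)-5-methylphenyl]-1,3-dioxolane | C#COc1c(OCC=C)cc(C)cc1C1OCCO1 | intermediate
10 | methyl 5-methyl-3-oxohexanoate | CC(C)CC(=O)CC(=O)OC | starting material
11 | methyl (S)-3-hydroxy-5-methylhexanoate | COC(=O)C[C@@H](O)CC(C)C | intermediate
12 | methyl (S)-3-(tert-butyldimethylsilyloxy)-5-methylhexanoate | COC(=O)C[C@@H](O[Si](C)(C)C(C)(C)C)CC(C)C | intermediate
13 | (S)-3-(tert-butyldimethylsilyloxy)-5-methylhexanoic acid | OC(=O)C[C@@H](O[Si](C)(C)C(C)(C)C)CC(C)C | intermediate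
14 | diallyl malonate | C=CCOC(=O)CC(=O)OCC=C | starting material
15 | (S)-3-(tert-butyldimethylsilyloxy)-5-methylhexanoyl chloride | ClC(=O)C[C@@H](O[Si](C)(C)C(C)(C)C)CC(C)C | intermediate (not isolated)
16 | diallyl 2-[(S)-3-(tert-butyldimethylsilyloxy)-5-methylhexanoyl]malonate (largely enolised) | C=CCOC(=O)C(C(=O)OCC=C)C(=O)C[C@@H](O[Si](C)(C)C(C)(C)C)CC(C)C | intermediate
17 | diallyl 2-[(S)-3-(tert-butyldimethylsilyloxy)-1-methoxy-5-methylhexylidene]malonate | C=CCOC(=O)C(C(=O)OCC=C)=C(OC)C[C@@H](O[Si](C)(C)C(C)(C)C)CC(C)C | intermediate
18 | diallyl 2-[(S,E)-3-(tert-butyldimethylsilyloxy)-2-(dimethylaminomethylidene)-1-methoxy-5-methylhexylidene]malonate | C=CCOC(=O)C(C(=O)OCC=C)=C(OC)/C(=C/N(C)C)[C@@H](O[Si](C)(C)C(C)(C)C)CC(C)C | intermediate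
19 | diallyl 2-[(S)-3-(tert-butyldimethylsilyloxy)-2-(hydroxymethylidene)-1-methoxy-5-methylhexylidene]malonate (enol geometry mobile) | C=CCOC(=O)C(C(=O)OCC=C)=C(OC)C(=CO)[C@@H](O[Si](C)(C)C(C)(C)C)CC(C)C | intermediate (not isolated)
20 | allyl 5-[(S)-1-(tert-butyldimethylsilyloxy)-3-methylbutyl]-4-methoxy-2-oxo-2H-pyran-3-carboxylate | C=CCOC(=O)C1=C(OC)C([C@@H](O[Si](C)(C)C(C)(C)C)CC(C)C)=COC1=O | intermediate
21 | allyl 8-[2-(allyloxy)-6-(1,3-dioxolan-2-yl)-4-methylphenoxy]-6-[(S)-1-(tert-butyldimethylsilyloxy)-3-methylbutyl]-5-methoxy-3-oxo-2-oxabicyclo[2.2.2]octa-5,7-diene-4-carboxylate (both bridgehead diastereomers) | O=C1OC2C([C@@H](O[Si](C)(C)C(C)(C)C)CC(C)C)=C(OC)C1(C(=O)OCC=C)C(Oc3c(OCC=C)cc(C)cc3C3OCCO3)=C2 | intermediate (not isolated)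
22 | allyl 6-[2-(allyloxy)-6-(1,3-dioxolan-2-yl)-4-methylphenoxy]-3-[(S)-1-(tert-butyldimethylsilyloxy)-3-methylbutyl]-2-methoxybenzoate | C=CCOC(=O)c1c(OC)c([C@@H](O[Si](C)(C)C(C)(C)C)CC(C)C)ccc1Oc1c(OCC=C)cc(C)cc1C1OCCO1 | intermediate
23 | allyl 6-[2-(allyloxy)-6-formyl-4-methylphenoxy]-3-[(S)-1-(tert-butyldimethylsilyloxy)-3-methylbutyl]-2-methoxybenzoate | C=CCOC(=O)c1c(OC)c([C@@H](O[Si](C)(C)C(C)(C)C)CC(C)C)ccc1Oc1c(OCC=C)cc(C)cc1C=O | intermediate
24 | 3-[(S)-1-(tert-butyldimethylsilyloxy)-3-methylbutyl]-6-(2-formyl-6-hydroxy-4-methylphenoxy)-2-methoxybenzoic acid | COc1c([C@@H](O[Si](C)(C)C(C)(C)C)CC(C)C)ccc(Oc2c(O)cc(C)cc2C=O)c1C(=O)O | intermediate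
25 | tenellic acid B | COc1c([C@@H](O)CC(C)C)ccc(Oc2c(O)cc(C)cc2C=O)c1C(=O)O | target

## Step count and uncertain steps

Total step count: 17. Longest linear sequence: 11 steps (steps 7 to 17); the ring B branch (steps 1 to 6) joins at step 14.

**Step 14 (key step).** The most likely failure is thermal oligomerisation of the terminal aryl ynol ether outrunning a slow cycloaddition, because the 4-methoxy group raises the LUMO of the diene and the C5 branch hinders it. If the temperature had to be raised far beyond 130 °C, Claisen rearrangement of the ring B allyl ether would begin to compete.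

The fallback keeps the bond set but gives the diene an acceptor in place of the donor. It sets out from pyrone 20.
- BCl3 in CH2Cl2 at −78 °C, guided by chelation between the C4 oxygen and the ester carbonyl, would cleave the methyl ether to the 4-hydroxypyrone ester F1.
- Ac2O/pyridine at 0 °C would give the 4-acetoxypyrone ester F2.
- With 9 in toluene at 60–80 °C, F2 should react through the acetoxy-substituted bridged lactone F3 to the ring A aryl acetate F4.
- K2CO3 in MeOH at 0 °C would free the C2 phenol F5; the 2,6-disubstituted allyl benzoate is too hindered to transesterify.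
- MeI/K2CO3 in DMF would methylate F5 and return to the route at 22.

**Step 12.** The likely failure is β-elimination of the silyloxy group from the vinylogous carbanion (E1cB), or no condensation at all, because the methylene group is flanked by a branched, silyloxy-bearing carbon.

The fallback introduces the one-carbon unit earlier, at −78 °C, by a Claisen formylation. It sets out from silyl ether 12.
- LiN(iPr)2 in THF at −78 °C and then 2,2,2-trifluoroethyl formate would give the α-formyl ester enol F6.
- Me2SO4/K2CO3 in DMF at 0 °C would give the (E)-β-methoxyacrylate methyl ester F7, which no longer has an acidic α-hydrogen.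
- LiOH would give the methoxyacrylic acid F8.
- The chloroenamine of step 10 would give the methoxyacryloyl chloride F9 (not isolated), and acylation of malonate 14 with MgCl2/Et3N would give the methoxymethylidene acylmalonate F10.
- Me3SiCHN2 would give the bis(enol ether) F11.
- TsOH in wet THF would hydrolyse the terminal enol ether of F11 to 19, which closes to pyrone 20 as in step 13, where the route is rejoined.

**Step 13.** The likely failures are loss of the silyl ether by acid-assisted ionisation next to the electron-rich enamine or enol, and hydrolysis of the C4 methyl enol ether before the ring has closed.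

The fallback separates hydrolysis from ring closure and closes the ring under base. It sets out from 18: the enamine would be hydrolysed in a two-phase system buffered near pH 4–5 (aqueous NaH2PO4, CH2Cl2) and the formyl enol 19 isolated; lactonisation would then be run with catalytic DBU in toluene at room temperature, as an acyl substitution by the enolate oxygen with no acid present. The route is rejoined at 20. No new compound is involved.

**Step 6.** The likely failure is decomposition of the terminal ynol ether during warming, work-up and chromatography (oligomerisation, or hydration to the aryl acetate on silica).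

The fallback carries the alkyne in a stable, storable form. It sets out from 7: after the same treatment with n-BuLi, acetylide 8 would be quenched with Me3SiCl to give the C-silylated ynol ether F12, which can be purified and stored. K2CO3 in MeOH at 0 °C, immediately before step 14, would release 9, where the route is rejoined.

## Further compounds

F1 | step 14 | allyl 5-[(S)-1-(tert-butyldimethylsilyloxy)-3-methylbutyl]-4-hydroxy-2-oxo-2H-pyran-3-carboxylate | C=CCOC(=O)C1=C(O)C([C@@H](O[Si](C)(C)C(C)(C)C)CC(C)C)=COC1=O
F2 | step 14 | allyl 4-acetoxy-5-[(S)-1-(tert-butyldimethylsilyloxy)-3-methylbutyl]-2-oxo-2H-pyran-3-carboxylate | C=CCOC(=O)C1=C(OC(C)=O)C([C@@H](O[Si](C)(C)C(C)(C)C)CC(C)C)=COC1=O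
F3 | step 14 | allyl 5-acetoxy-8-[2-(allyloxy)-6-(1,3-dioxolan-2-yl)-4-methylphenoxy]-6-[(S)-1-(tert-butyldimethylsilyloxy)-3-methylbutyl]-3-oxo-2-oxabicyclo[2.2.2]octa-5,7-diene-4-carboxylate (not isolated) | O=C1OC2C([C@@H](O[Si](C)(C)C(C)(C)C)CC(C)C)=C(OC(C)=O)C1(C(=O)OCC=C)C(Oc3c(OCC=C)cc(C)cc3C3OCCO3)=C2
F4 | step 14 | allyl 2-acetoxy-6-[2-(allyloxy)-6-(1,3-dioxolan-2-yl)-4-methylphenoxy]-3-[(S)-1-(tert-butyldimethylsilyloxy)-3-methylbutyl]benzoate | C=CCOC(=O)c1c(OC(C)=O)c([C@@H](O[Si](C)(C)C(C)(C)C)CC(C)C)ccc1Oc1c(OCC=C)cc(C)cc1C1OCCO1
F5 | step 14 | allyl 6-[2-(allyloxy)-6-(1,3-dioxolan-2-yl)-4-methylphenoxy]-3-[(S)-1-(tert-butyldimethylsilyloxy)-3-methylbutyl]-2-hydroxybenzoate | C=CCOC(=O)c1c(O)c([C@@H](O[Si](C)(C)C(C)(C)C)CC(C)C)ccc1Oc1c(OCC=C)cc(C)cc1C1OCCO1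
F6 | step 12 | methyl (S)-3-(tert-butyldimethylsilyloxy)-2-(hydroxymethylidene)-5-methylhexanoate (enol of the α-formyl ester) | COC(=O)C(=CO)[C@@H](O[Si](C)(C)C(C)(C)C)CC(C)C
F7 | step 12 | methyl (S,E)-3-(tert-butyldimethylsilyloxy)-2-(methoxymethylidene)-5-methylhexanoate | CO/C=C(/C(=O)OC)[C@@H](O[Si](C)(C)C(C)(C)C)CC(C)C
F8 | step 12 | (S,E)-3-(tert-butyldimethylsilyloxy)-2-(methoxymethylidene)-5-methylhexanoic acid | CO/C=C(/C(=O)O)[C@@H](O[Si](C)(C)C(C)(C)C)CC(C)C
F9 | step 12 | (S,E)-3-(tert-butyldimethylsilyloxy)-2-(methoxymethylidene)-5-methylhexanoyl chloride (not isolated) | CO/C=C(/C(=O)Cl)[C@@H](O[Si](C)(C)C(C)(C)C)CC(C)C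
F10 | step 12 | diallyl 2-[(S,E)-3-(tert-butyldimethylsilyloxy)-2-(methoxymethylidene)-5-methylhexanoyl]malonate | C=CCOC(=O)C(C(=O)OCC=C)C(=O)/C(=C/OC)[C@@H](O[Si](C)(C)C(C)(C)C)CC(C)C
F11 | step 12 | diallyl 2-[(S,E)-3-(tert-butyldimethylsilyloxy)-1-methoxy-2-(methoxymethylidene)-5-methylhexylidene]malonate | C=CCOC(=O)C(C(=O)OCC=C)=C(OC)/C(=C/OC)[C@@H](O[Si](C)(C)C(C)(C)C)CC(C)C
F0 | step 13 | none | none
F12 | step 6 | 2-[3-(allyloxy)-5-methyl-2-{[(trimethylsilyl)ethynyl]oxy}phenyl]-1,3-dioxolane | C[Si](C)(C)C#COc1c(OCC=C)cc(C)cc1C1OCCO1
A1 | alternative 1 | 3-[2-(1,3-dioxolan-2-yl)-6-(methoxymethoxy)-4-methylphenoxy]-6-[(S)-1-(tert-butyldimethylsilyloxy)-3-methylbutyl]-2-[(4-methoxybenzyloxy)methyl]phenol | Oc1c([C@@H](O[Si](C)(C)C(C)(C)C)CC(C)C)ccc(Oc2c(OCOC)cc(C)cc2C2OCCO2)c1COCc1ccc(OC)cc1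
A2 | alternative 1 | (S,E)-5-(tert-butyldimethylsilyloxy)-1-diazo-7-methyloct-3-en-2-one | [N-]=[N+]=CC(=O)/C=C/[C@@H](O[Si](C)(C)C(C)(C)C)CC(C)C
A3 | alternative 1 | 2-{3-(methoxymethoxy)-2-[3-(4-methoxybenzyloxy)prop-1-ynyloxy]-5-methylphenyl}-1,3-dioxolane | COCOc1cc(C)cc(C2OCCO2)c1OC#CCOCc1ccc(OC)cc1
A4 | alternative 2 | allyl 3-{2-(tert-butoxycarbonyl)-4-[(S)-1-(tert-butyldimethylsilyloxy)-3-methylbutyl]-3-methoxyphenoxy}-4-(methoxycarbonyl)-6-methyl-2-oxocyclohex-3-ene-1-carboxylate | C=CCOC(=O)C1C(C)CC(C(=O)OC)=C(Oc2ccc([C@@H](O[Si](C)(C)C(C)(C)C)CC(C)C)c(OC)c2C(=O)OC(C)(C)C)C1=O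
A5 | alternative 2 | tert-butyl 6-[4-(allyloxy)-2,4-dioxobutoxy]-3-[(S)-1-(tert-butyldimethylsilyloxy)-3-methylbutyl]-2-methoxybenzoate | C=CCOC(=O)CC(=O)COc1ccc([C@@H](O[Si](C)(C)C(C)(C)C)CC(C)C)c(OC)c1C(=O)OC(C)(C)C
A6 | alternative 2 | methyl (E)-2-oxopent-3-enoate | C/C=C/C(=O)C(=O)OC
A7 | alternative 3 | 6-[2-(allyloxy)-6-(1,3-dioxolan-2-yl)-4-methylphenoxy]-3-[(S)-1-(tert-butyldimethylsilyloxy)-3-methylbutyl]-2-methoxybenzoic acid | COc1c([C@@H](O[Si](C)(C)C(C)(C)C)CC(C)C)ccc(Oc2c(OCC=C)cc(C)cc2C2OCCO2)c1C(=O)O
A8 | alternative 3 | 4-[(S)-1-(tert-butyldimethylsilyloxy)-3-methylbutyl]-3-methoxy-2-(trimethylsilyl)phenyl trifluoromethanesulfonate | COc1c([C@@H](O[Si](C)(C)C(C)(C)C)CC(C)C)ccc(OS(=O)(=O)C(F)(F)F)c1[Si](C)(C)C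
A9 | alternative 3 | 2-(allyloxy)-6-(1,3-dioxolan-2-yl)-4-methylphenol | Oc1c(OCC=C)cc(C)cc1C1OCCO1
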